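The neighbour of dusk, the same flask read at 20 min, comes last; first you need the flasks as charged and what is asked of them.

| flask | substrate | coupling partner | protic impurity | time | remark |
|---|---|---|---|---|---|
| dusk | 0.50 M | 0.300 M (fed, over 8.0 min) | 0.0250 M | 12 min | all else is in the flask from the start; the feed brings no volume worth counting |
| autumn | 0.50 M | 0.300 M | 0.0250 M | 12 min | everything together at the start |
| noon | 0.50 M (fed, over 8.0 min) | 0.300 M | 0.0250 M | 12 min | all else is in the flask from the start; the feed brings no volume worth counting |

- the flask that comes out highest in share of target in target plus isomer of the product, or "all alike" when all lie within 1.5 percentage points (dusk / autumn / noon / all alike)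
- share of target in target plus isomer of the product at the end, dusk
- share of target in target plus isomer of the product at the end, autumn
- share of target in target plus isomer of the product at the end, noon

- a species is counted by the substrate in it: one side product counts as two
- amounts and yields of target count crystals too
- given per volume of solution although it is solid: crystals
- run time (dusk): 12 min

    substrate ⇌ tautomer (K1 = 1.1, k1 = 0.012 s⁻¹)
    substrate + coupling partner → isomer of the product (k2 = 0.0080 M⁻¹ s⁻¹)
    coupling partner + tautomer → target (k3 = 0.012 M⁻¹ s⁻¹)
    crystals ⇌ target, rate k4*(cs4 - [target]) while solid is left; crystals form when [target] > cs4 (cs4 = 7.0 mM, k4 = 0.30 s⁻¹)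
    coupling partner + protic impurity → quenched reagent (k5 = 0.054 M⁻¹ s⁻¹)
    substrate + tautomer → side product (k6 = 0.019 M⁻¹ s⁻¹)

1. Substrate turns reversibly into tautomer, and coupling partner takes tautomer to target and substrate to isomer of the product. In fractions of the substrate charge, target grows as 0.012 M⁻¹ s⁻¹ times the tautomer fraction and isomer as 0.0080 M⁻¹ s⁻¹ times the substrate fraction, each times the same partner.

2. At balance, the tautomer fraction over the substrate fraction is 1.1. Fold the three constants into 1.65, the balance ratio, meaning target formed per isomer formed while substrate and tautomer stand in balance. This is the selectivity factor.

3. Reading it off gives a share of 62.3 %. The number holds no feed, so it cannot yet tell the flasks apart.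

4. Now test it by counting half-lives. In dusk, the feed of 8.0 min is longer than the forward half-life of substrate, 0.96 min, spanning 8.33 of them, so I expect dusk nearest 62.3 %. In autumn, the whole charge of partner meets substrate at the start with no tautomer charged, so isomer can form before balance stands, although the half-life of substrate by that step, 4.8 min, is longer than the forward half-life of 0.96 min; I therefore do not trust the balance ratio for the start of autumn. In noon, fresh substrate enters throughout the feed. One number is not enough: I commit to dusk highest, and give autumn and noon no figure beyond lying lower.

5. The forecast says dusk, with 60 % for dusk, 47 % for autumn and 57 % for noon: “dusk comes closest to the limit because the substrate equilibrates before much partner is present”.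

6. The simulation gives dusk highest: dusk 60.0 %, autumn 49.1 %, noon 50.7 %.

7. The forecast and I agree on dusk; its noon stands 6.3 percentage points above the result. In dusk, by 1.20 min, the step from substrate to tautomer had 80 % of its turnover up to the asked time behind it, and the step to target 3.1 %. In noon, at the end of the feed (8.00 min), tautomer stood at 20.3 % and substrate at 27.4 %, a ratio of 0.741, lower than the balance value 1.1.

8. For dusk read later, the balance ratio says new target and new isomer should arrive at 1.65 to one. Between the two readings, target went from 14.9 % to 18.2 % and isomer from 9.91 % to 12.0 %, a ratio of 1.61, and the share reads 60.3 %.

The constants were set for the occasion.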